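Take the last reading, at 50.0 min: the west flask, which is the flask asked about, has then run for a third of its 2.5 h.

- west: substrate 0.10 M; reagent 0.10 M; capture agent 2 mM; the very flask that is asked about, followed so far
- flask: substrate 0.10 M; reagent 0.100 M; capture agent 2.00 mM; time 2.5 h
west run (percent of the substrate charged)

| time / min | target / % | side product / % |
|---|---|---|
| 3.00 | 16.0 | 22.0 |
| 8.00 | 21.5 | 45.7 |
| 15.0 | 23.1 | 58.9 |
| 25.0 | 23.9 | 65.1 |
| 30.0 | 24.4 | 66.6 |
| 50.0 | 24.7 | 68.4 |

(readings scatter by 0.3 percentage points)
1. share of target in target plus side product at 6.0 s
2. share of target in target plus side product at 2.5 h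
3. which of target and side product there is more of at 2.5 h

You want the late log odds, the decimal logarithm of [target]/[side product], which is the selectivity written in powers of ten. Before taking its value, ask which input has to be known well.

Start with the target reading. It rose 0.3 percentage points between the last two readings, the size of the scatter 0.3 points, and a shift of that size moves the log odds by 0.00531. The same shift on side product moves them by 0.00191, less because side product is the larger reading. The remainder is another matter: 6.90 % of the substrate charged is in neither product. All of it in side product moves the log odds by 0.0417, and all of it in target by 0.107. So the remainder moves the log odds more than the scatter does.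

Now the number: the late log odds are −0.442. I commit to keeping them, which gives a share of 26.5 %. Even with the whole remainder on target, the log odds are −0.335, so side product stays ahead. The time 6.0 s lies 1.48 powers of ten before the first reading, so I make no reckoning there.

The forecast gives 95 % (85 % to 99 %) at 6.0 s, 26 % (25 % to 27 %) at 2.5 h, and side product ahead, holding that “direct branching gives about one quarter target”. Its late share stands a little below mine.

The flask gives 94.2 % at 6.0 s and 26.4 % at 2.5 h, with side product ahead: target 25.4 %, side product 70.7 %.

    substrate + reagent → intermediate A (k = 0.0720 M⁻¹ s⁻¹)
    substrate + reagent → target (k = 0.0250 M⁻¹ s⁻¹)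
    intermediate A → intermediate B (k = 0.00670 s⁻¹)
    intermediate B → side product (k = 0.00300 s⁻¹)
    reagent + intermediate B → intermediate C (k = 0.00350 M⁻¹ s⁻¹)
    intermediate C ⇌ intermediate D (K = 1.40, k = 0.0470 s⁻¹)
    intermediate A → side product (k = 0.00710 s⁻¹)
    capture agent + intermediate B → trapped intermediate (k = 0.140 M⁻¹ s⁻¹)

This flask ends at log odds of −0.445, against the carried −0.442. At the start, substrate enters the step to intermediate A 2.9 times as fast as the step to target, which is −0.462 in the same measure. The neighbour flask with 0.025 M of reagent has 0 % of its reagent left and 75.0 % of its substrate unused at 2.5 h, with target at 6.44 % and side product at 17.9 %, and its log odds are −0.444.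

(The runs come from a simulation on assumed constants, noise included.)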